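Amounts first: gamma and theta get the same reagent, 0.450 M, but gamma holds 0.25 M of substrate for 8.0 h and theta holds 1.0 M for 2.0 h.

| flask | substrate | reagent | temperature | remark | time |
|---|---|---|---|---|---|
| Sunday's | 0.36 M | 0.45 M | 20 °C | run made earlier |  |
| Monday's | 1.1 M | 0.45 M | 31 °C | run made earlier |  |
| gamma | 0.25 M | 0.450 M | 25 °C |  | 8.0 h |
| theta | 1.0 M | 0.450 M | 25 °C |  | 2.0 h |

- Sunday's (time / h: target / %, side product / %): 0.333: 0.6, 0; 0.667: 0.7, 0; 1.00: 1.9, 2.1; 2.00: 4.5, 5.4; 4.00: 8.5, 10.5
- Monday's (time / h: target / %, side product / %): 0.333: 1.1, 2.2; 0.667: 2.2, 5.0; 1.00: 2.8, 6.5; 2.00: 2.9, 12.0; 4.00: 2.2, 16.0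

(each reading ± 0.5 percentage points)

- the analysis behind the earlier runs scatters by 0.5 percentage points, standard deviation
- candidate steps: intermediate B <-> intermediate C; intermediate C <-> intermediate D; substrate + reagent -> intermediate A; reagent + intermediate A -> target; intermediate A -> intermediate B; target -> over-reaction product; intermediate A -> side product

- which one finishes higher in share of target in all that became target or side product or over-reaction product ("neither" within 2 percentage points) (gamma / theta / neither)
- share of target in all that became target or side product or over-reaction product, gamma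
- share of target in all that became target or side product or over-reaction product, theta

Among the candidate steps, intermediate A leaves with reagent to target, unaided to side product, or unaided to intermediate B. For the split between target and side product, I take as the zero of my scale the reagent level c* at which the first two of these exits run equal; its reciprocal is the selectivity factor. Charged reagent times side product over target reads 0.556 M at 20 °C from Sunday's last reading and 1.04 M at 31 °C from Monday's reading at 1.00 h. Since 25 °C lies between them, I take their geometric mean, 0.762 M, as the balance concentration c*.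

At reagent level c, the part of the target-or-side-product flow made as target is c/(c + c*), which at the charged reagent gives me 37.1 % in both flasks. The flasks should then part by over-reaction, and gamma stands longer than theta, so I expect theta ahead.

The forecast also says theta, with 23 % for gamma and 36 % for theta, holding that “their formation selectivity is similar, about 40% target”; that figure differs from mine.

The flasks give theta, with 18.6 % for gamma and 28.4 % for theta, which puts theta 7.6 percentage points below the forecast.

    intermediate B ⇌ intermediate C (K = 6.20, k = 7.90 × 10⁻⁶ s⁻¹, Ea = 109 kJ mol⁻¹, ΔH = 13.0 kJ mol⁻¹)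
    intermediate C ⇌ intermediate D (K = 40.0, k = 1.40 × 10⁻⁵ s⁻¹, Ea = 101 kJ mol⁻¹, ΔH = 12.0 kJ mol⁻¹)
    substrate + reagent → intermediate A (k = 2.30 × 10⁻⁴ L mol⁻¹ s⁻¹, Ea = 69.0 kJ mol⁻¹)
    reagent + intermediate A → target (k = 2.30 × 10⁻⁴ L mol⁻¹ s⁻¹, Ea = 76.0 kJ mol⁻¹)
    intermediate A → intermediate B (k = 9.20 × 10⁻⁵ s⁻¹, Ea = 89.0 kJ mol⁻¹)
    target → over-reaction product (k = 4.70 × 10⁻⁵ s⁻¹, Ea = 104 kJ mol⁻¹)
    intermediate A → side product (k = 9.00 × 10⁻⁵ s⁻¹, Ea = 89.0 kJ mol⁻¹)
    (constants at 25 °C)

In gamma at 1.70 h, intermediate A's half-life is shorter by the side exit, 2.1 h, than by the target exit, 2.6 h, so reagent stands below balance there, and target plus over-reaction product makes 42.2 % of the three at the end, against my 37.1 %. At 8.00 h, gamma makes target at 0.446 of the rate it uses it.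

A neighbour of gamma charged with 1.1 M of reagent gets, from c*, 59.1 % of the target-or-side-product flow made as target. The flask gives 68.7 %, of which 32.5 % of the substrate charged stands as over-reaction product and 19.0 % as target, for a share of 25.4 %.

The numbers in the tables stem from a simulated flask on assumed constants, noise included.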